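Spring is the flask I reckon on, for at 1.50 reagent per substrate charged it holds less reagent per substrate than any of the others.

| flask | substrate | reagent | remark | time |
|---|---|---|---|---|
| epsilon | 0.0010 M (in portions, 4) | 2.8 mM | run made earlier; portions every 15 s |  |
| zeta | 0.0010 M (in portions, 4) | 6.3 mM | run made earlier; portions every 15 s |  |
| gamma | 0.0010 M (in portions, 4) | 11 mM | run made earlier; portions every 15 s |  |
| beta | 0.0011 M (in portions, 4) | 4 mM | run made earlier; portions every 15 s |  |
| dawn | 5.0 × 10⁻⁴ M (in portions, 4) | 6.00 mM | the portions of substrate follow each other after 25 s, the first at the start | 6.0 min |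
| winter | 0.0015 M (in portions, 4) | 15.0 mM | the portions of substrate follow each other after 15 s, the first at the start | 6.0 min |
| midnight | 0.0020 M (in portions, 4) | 8.00 mM | the portions of substrate follow each other after 50 s, the first at the start | 6.0 min |
| dusk | 0.0010 M (in portions, 4) | 4.00 mM | the portions of substrate follow each other after 15 s, the first at the start | 6.0 min |
| autumn | 0.0010 M (in portions, 4) | 2.50 mM | the portions of substrate follow each other after 60 s, the first at the start | 6.0 min |
| spring | 0.0040 M (in portions, 4) | 6.00 mM | the portions of substrate follow each other after 15 s, the first at the start | 6.0 min |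

| run | time / min | target / % | substrate / % |
|---|---|---|---|
| epsilon | 0.333 | 10.3 | 37.3 |
| epsilon | 0.667 | 18.4 | 43.6 |
| epsilon | 1.33 | 33.6 | 37.4 |
| epsilon | 2.00 | 37.1 | 21.0 |
| epsilon | 4.00 | 37.1 | 4.6 |
| zeta | 0.333 | 15.8 | 28.8 |
| zeta | 0.667 | 28.3 | 32.0 |
| zeta | 1.33 | 44.3 | 23.7 |
| zeta | 2.00 | 45.9 | 10.8 |
| zeta | 4.00 | 47.9 | 1.4 |
| gamma | 0.333 | 19.1 | 21.1 |
| gamma | 0.667 | 31.1 | 24.5 |
| gamma | 1.33 | 48.1 | 17.4 |
| gamma | 2.00 | 52.4 | 5.4 |
| gamma | 4.00 | 53.1 | 0.8 |
| beta | 0.833 | 27.9 | 54.0 |
| beta | 1.50 | 37.9 | 26.1 |
| beta | 2.50 | 42.1 | 11.9 |
| beta | 3.00 | 42.1 | 7.5 |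
| beta | 4.00 | 42.9 | 3.8 |

(standard deviation of a reading: 1 percentage point)



- the flasks put in order of amount of target, in percent of the substrate charged, best first, at 6.0 min (dawn / winter / midnight / dusk / autumn / spring)
- the amount of target, in percent of the substrate charged of the flask you put first, at 6.0 min
- the amount of target, in percent of the substrate charged of the flask you put last, at 6.0 min

In epsilon, between 2.00 min and 4.00 min, target stands at 37.1% while substrate falls from 21.0% to 4.6%, so late substrate brings no net target. I read that flat stretch as a balance: target is made as fast as substrate removes it. If both steps need substrate, substrate cancels from the balance, and reagent is left against target. So I compare flasks by their equivalents, reagent over substrate, with portions every 15 s.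

Across the earlier runs the final target climbs with equivalents, from 37.1% at 2.80 to 53.1% at 11.0. That is a reading with a scatter of 1 percentage point: a gain per e-fold of equivalents of 12 points.

This gives a bracket for spring. From above, fewer equivalents than epsilon should mean less than epsilon's 37.1%, and carrying the gain down to 1.50 tightens that to 29.8%. From below, I assume spring makes at least the concentration of target that zeta reached on nearly the same reagent, which is 12.0% of spring's larger charge.

The forecast gives winter > spring > dusk > dawn > midnight > autumn, with 56% first and 18% last. Of this flask it says “Spring's 4 mM substrate depletes the 6 mM reagent somewhat, giving about 44.” That 44 percent stands above my bracket.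

The flasks give dawn > winter > dusk > autumn > midnight > spring, with 53.9% first and 19.0% last. Spring holds 19.0%, inside the bracket and below the line's 29.8%.

    substrate + reagent → target (k = 10.9 L mol⁻¹ s⁻¹)
    2 reagent → side product A (k = 2.52 L mol⁻¹ s⁻¹)
    target ⇌ isomer of the product (K = 0.440, k = 0.330 s⁻¹)
    substrate + target → side product B (k = 11.8 L mol⁻¹ s⁻¹)

In spring at 0.575 min, substrate goes into target 2.7 times as fast, at that moment, as it goes with target into side product B. By 6.00 min target is made at 0.522 of the rate at which it is used up.

The neighbour of spring takes 0.0016 M of substrate, so its reagent comes to 3.75 equiv, inside the range of the earlier runs, and the gain gives it 40.5%. The flask holds 40.1%.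

The readings come from a simulation with made-up constants; the scatter is artificial.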